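**Plan**

- Retrosynthesis: the two aryl O–Si bonds and the acid oxidation level at C1 are taken back first (12 ⇐ 11 ⇐ aldehyde 10). The C2–CH2 bond between the acid α-carbon and the methylene next to the aryl ketone is cut next, giving dienal 5 and phenacyl bromide 9. Last, the C3–C4 bond of 5 is cut to geranyl bromide and a C3 acetal Grignard reagent.
- Forward: geranyl bromide is extended to 5 (steps 1–2), 2',5'-dihydroxyacetophenone is silylated and brominated to 9 (steps 3–4), and the halves are joined in step 5. Pinnick oxidation and desilylation follow; no ring is formed.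
- Enabling feature: the carboxyl carbon C1 and the aryl ketone C=O are 1,4-related across the C2–CH2 bond. With C1 held as an aldehyde, C2 is the nucleophilic β-carbon of a chiral enamine. The CH2 next to the carbonyl of the 2,5-dioxygenated benzoyl ring gives, from its bromide, an electrophilic α-keto radical. The nearest alkene (C5=C6) is too close to C2 for a favourable radical ring closure.
- Stereochemistry: the only stereocentre, C2 (S), is set in step 5 by the (2S,5R)-imidazolidinone catalyst (Re-face attack on the E-enamine). It is not exposed to enolising conditions afterwards. Both olefins come unchanged from geranyl bromide.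

Key step: step 5

Remark: the sense of induction in step 5 is taken from the accepted shielding model of the imidazolidinone enamine. The (2S,5R) catalyst (D-alanine series) is the enantiomer expected to give (S)-10, and this is to be confirmed on 10 by correlation.

**Route**

Step 1
Reactants: 1 2-(2-bromoethyl)-1,3-dioxolane; 2 geranyl bromide, (2E)-1-bromo-3,7-dimethylocta-2,6-diene
Product: 4 2-[(4E)-5,9-dimethyldeca-4,8-dien-1-yl]-1,3-dioxolane, via Grignard reagent 3 (not isolated)
Conditions: Mg, THF, 25–30 °C (1 → 3); then 2, Li2CuCl4 (3 mol%), THF, −10 → 0 °C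
Reagents that add atoms: none
Why: Copper-catalysed (Kochi-type) cross-coupling of a primary alkyl Grignard reagent with an allylic bromide should take place at the unhindered primary α-carbon of 2 with retention of the E-trisubstituted alkene, and the dioxolane is inert to the organometallic species.

Step 2
Reactants: 4 2-[(4E)-5,9-dimethyldeca-4,8-dien-1-yl]-1,3-dioxolane
Product: 5 (5E)-6,10-dimethylundeca-5,9-dienal
Conditions: 1 M aq. HCl, THF, 23 °C
Reagents that add atoms: water, O
Why: Acid-catalysed acetal hydrolysis; dilute aqueous acid at room temperature should be too weak and too wet to protonate the trisubstituted alkenes or to start a Prins closure of the aldehyde onto C5=C6.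

Step 3
Reactants: 6 1-(2,5-dihydroxyphenyl)ethan-1-one (2',5'-dihydroxyacetophenone)
Product: 7 1-[2,5-bis(tert-butyldimethylsilyloxy)phenyl]ethan-1-one
Conditions: TBSCl (2.5 equiv), imidazole (5 equiv), DMF, 23 → 40 °C
Reagents that add atoms: tert-butyldimethylsilyl chloride, CC(C)(C)[Si](C)(C)Cl
Why: Imidazole-promoted silylation of both phenols (the hydrogen-bonded ortho OH needs the excess and gentle warming); the silyl ethers should keep the hydroquinone from acting as reductant or H-donor in step 5, from closing onto the CH2Br carbon, and from being chlorinated in step 6.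

Step 4
Reactants: 7 1-[2,5-bis(tert-butyldimethylsilyloxy)phenyl]ethan-1-one
Product: 9 2-bromo-1-[2,5-bis(tert-butyldimethylsilyloxy)phenyl]ethan-1-one, via trimethylsilyl enol ether 8 (not isolated)
Conditions: TMSOTf, Et3N, CH2Cl2, 0 °C; cold NaHCO3 wash, crude 8 in THF; NBS, 0 °C
Reagents that add atoms: N-bromosuccinimide, O=C1CCC(=O)N1Br
Why: Soft enolisation to the silyl enol ether followed by electrophilic bromination with NBS should place bromine on the enol carbon only, avoiding the ring bromination that direct treatment of the electron-rich aryl ketone with Br2 would risk.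

Step 5
Reactants: 5 (5E)-6,10-dimethylundeca-5,9-dienal; 9 2-bromo-1-[2,5-bis(tert-butyldimethylsilyloxy)phenyl]ethan-1-one
Product: 10 (2S,5E)-2-{2-[2,5-bis(tert-butyldimethylsilyloxy)phenyl]-2-oxoethyl}-6,10-dimethylundeca-5,9-dienal
Conditions: 5 (2 equiv), (2S,5R)-2-tert-butyl-3,5-dimethylimidazolidin-4-one·TfOH (20 mol%), Ru(bpy)3Cl2 (0.5 mol%), 2,6-lutidine (2 equiv), degassed DMF, blue LEDs, 23 °C
Reagents that add atoms: none
Why: The catalyst condenses with 5 to an E-enamine, photoexcited Ru(II) is reductively quenched to Ru(I), which transfers an electron to 9 so that bromide leaves and the electrophilic α-keto (phenacyl) radical forms; this radical adds to the enamine β-carbon (the future C2), and the resulting α-amino radical is oxidised (by excited Ru(II) or by chain transfer to a second molecule of 9) to the iminium ion, which is hydrolysed to 10 with release of the catalyst. The closest known reaction type is the merged photoredox–enamine organocatalytic α-alkylation of aldehydes with α-bromo ketones, for which phenacyl bromides are standard partners. No ring is closed. The new stereocentre C2 is under catalyst control: the enamine lies away from the tert-butyl group and the C5 methyl group of the (2S,5R) catalyst covers its Si face, so the radical should enter on the Re face and give the (S) configuration. The step needs chemoselectivity for the enamine over the two trisubstituted alkenes, which polarity matching should secure (electron-poor radical, electron-rich enamine), and it needs the α-amino radical to be oxidised faster than it can close 5-exo onto C5=C6, which its strongly reducing character and the high concentration of 9 should secure. The α-branched product no longer condenses readily with the hindered catalyst and 2,6-lutidine is too weak a base to enolise it, so the configuration should persist.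

Step 6
Reactants: 10 (2S,5E)-2-{2-[2,5-bis(tert-butyldimethylsilyloxy)phenyl]-2-oxoethyl}-6,10-dimethylundeca-5,9-dienal
Product: 11 (2S,5E)-2-{2-[2,5-bis(tert-butyldimethylsilyloxy)phenyl]-2-oxoethyl}-6,10-dimethylundeca-5,9-dienoic acid
Conditions: NaClO2, NaH2PO4, 2-methyl-2-butene (30 equiv), t-BuOH/H2O, 0 → 23 °C
Reagents that add atoms: sodium chlorite, [Na+].[O-]Cl=O
Why: Pinnick oxidation: chlorous acid adds to the aldehyde and fragments to the acid and HOCl, which the large excess of 2-methyl-2-butene should intercept before it reaches the two alkenes of the substrate, while the pH 3–4 buffer should neither enolise C2 nor cleave the aryl silyl ethers.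

Step 7
Reactants: 11 (2S,5E)-2-{2-[2,5-bis(tert-butyldimethylsilyloxy)phenyl]-2-oxoethyl}-6,10-dimethylundeca-5,9-dienoic acid
Product: 12 (2S,5E)-2-[2-(2,5-dihydroxyphenyl)-2-oxoethyl]-6,10-dimethylundeca-5,9-dienoic acid
Conditions: TBAF (3 equiv), AcOH (3 equiv), THF, 0 °C, Ar; pH 3 buffer work-up
Reagents that add atoms: none
Why: Fluoride-induced cleavage of the two aryl silyl ethers, buffered with acetic acid so that no free phenoxide of the oxidation-prone hydroquinone builds up; the alkenes, the ketone and the C2 stereocentre should be inert to these conditions.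

**Compound list**

1 | 2-(2-bromoethyl)-1,3-dioxolane | BrCCC1OCCO1 | starting material
2 | geranyl bromide, (2E)-1-bromo-3,7-dimethylocta-2,6-diene | CC(C)=CCC/C(C)=C/CBr | starting material
3 | [2-(1,3-dioxolan-2-yl)ethyl]magnesium bromide (formed in the flask) | Br[Mg]CCC1OCCO1 | intermediate
4 | 2-[(4E)-5,9-dimethyldeca-4,8-dien-1-yl]-1,3-dioxolane | CC(C)=CCC/C(C)=C/CCCC1OCCO1 | intermediate
5 | (5E)-6,10-dimethylundeca-5,9-dienal | CC(C)=CCC/C(C)=C/CCCC=O | intermediate
6 | 1-(2,5-dihydroxyphenyl)ethan-1-one | CC(=O)c1cc(O)ccc1O | starting material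
7 | 1-[2,5-bis(tert-butyldimethylsilyloxy)phenyl]ethan-1-one | CC(=O)c1cc(O[Si](C)(C)C(C)(C)C)ccc1O[Si](C)(C)C(C)(C)C | intermediate
8 | ({1-[2,5-bis(tert-butyldimethylsilyloxy)phenyl]ethenyl}oxy)trimethylsilane (formed in the flask) | C=C(O[Si](C)(C)C)c1cc(O[Si](C)(C)C(C)(C)C)ccc1O[Si](C)(C)C(C)(C)C | intermediate
9 | 2-bromo-1-[2,5-bis(tert-butyldimethylsilyloxy)phenyl]ethan-1-one | O=C(CBr)c1cc(O[Si](C)(C)C(C)(C)C)ccc1O[Si](C)(C)C(C)(C)C | intermediate
10 | (2S,5E)-2-{2-[2,5-bis(tert-butyldimethylsilyloxy)phenyl]-2-oxoethyl}-6,10-dimethylundeca-5,9-dienal | CC(C)=CCC/C(C)=C/CC[C@@H](CC(=O)c1cc(O[Si](C)(C)C(C)(C)C)ccc1O[Si](C)(C)C(C)(C)C)C=O | intermediate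
11 | (2S,5E)-2-{2-[2,5-bis(tert-butyldimethylsilyloxy)phenyl]-2-oxoethyl}-6,10-dimethylundeca-5,9-dienoic acid | CC(C)=CCC/C(C)=C/CC[C@@H](CC(=O)c1cc(O[Si](C)(C)C(C)(C)C)ccc1O[Si](C)(C)C(C)(C)C)C(=O)O | intermediate
12 | (2S,5E)-2-[2-(2,5-dihydroxyphenyl)-2-oxoethyl]-6,10-dimethylundeca-5,9-dienoic acid | CC(C)=CCC/C(C)=C/CC[C@@H](CC(=O)c1cc(O)ccc1O)C(=O)O | target

Total step count: 7
Longest linear sequence: 5 steps (1, 2, 5, 6, 7; the branch 3, 4, 5, 6, 7 is of equal length)

**Steps most likely to fail**

Step 5. The α-amino radical formed after C–C bond formation may close 5-exo onto C5=C6 before it is oxidised, turnover with the hindered, electron-rich bromoketone may be slow, and the enantiomeric purity may erode by enolisation of the product. The fallback is an auxiliary-controlled enolate alkylation at the acid oxidation level; it sets out from 5 (with 9) and comes back to the route at 11. Aldehyde 5 would be oxidised (NaClO2, NaH2PO4, 2-methyl-2-butene) to (5E)-6,10-dimethylundeca-5,9-dienoic acid F1. Pivaloyl chloride and Et3N in THF at −20 °C would give the mixed pivalic anhydride F2, which (R)-4-benzyloxazolidin-2-one and LiCl would convert in the same flask into the N-acyl oxazolidinone F3. NaHMDS in THF at −78 °C would give the sodium Z-enolate F4, which 9 should alkylate on the face away from the benzyl group (Evans alkylation) to give the (2S)-alkylated imide F5. LiOH/H2O2 in THF/H2O at 0 °C, quenched with Na2SO3 before work-up to spare the aryl silyl ethers, would remove the auxiliary and give 11.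

Step 4. NBS may also brominate the electron-rich bis(silyloxy)arene ring or brominate twice, and loss of the ortho silyl group from the product would be followed by closure of the phenoxide onto the CH2Br carbon. The fallback avoids the bromoketone altogether by oxidative (SOMO) enamine catalysis, a known α-enolation of aldehydes with enol silanes; it sets out from 7 (with 5) and comes back at 10. TBSOTf and Et3N in CH2Cl2 would convert 7 into the isolable tert-butyldimethylsilyl enol ether F6. F6 and 5 would then be combined with (2R,5R)-5-benzyl-2-tert-butyl-3-methylimidazolidin-4-one·TFA (20 mol%), ceric ammonium nitrate (2 equiv), 2,6-di-tert-butylpyridine and H2O in acetone at −20 °C. The enamine is oxidised to its radical cation, the enol silane adds to C2 on the face left open by the catalyst (expected to give S by the same shielding model), and oxidation and desilylation of the resulting α-silyloxy benzylic radical give 10. In this manifold no radical sits on C1, so the 5-exo pathway of step 5 is also absent. The acyl group should make the bis(silyloxy)arene hard enough to oxidise to survive the cerium(IV).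

Step 1. Attack at the tertiary γ-carbon (SN2′) may give the branched isomer, and the acetal Grignard reagent may decompose before it couples. The fallback replaces the organometallic coupling by alkylation of a sulfonyl carbanion followed by reductive desulfonylation; it sets out from 2 (with 1) and comes back at 4. Sodium p-toluenesulfinate in DMF at 23 °C would convert 2 into geranyl p-tolyl sulfone F7. n-BuLi in THF/DMPU at −78 °C would give the α-lithio sulfone F8, which bromide 1 should alkylate at the sulfonyl carbon to give the racemic acetal sulfone F9. PdCl2(dppp) (cat.) and LiBHEt3 in THF at 0 °C should then remove the sulfonyl group with retention of the position and E geometry of the alkene and give 4.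

**Further compounds**

F1 | step 5 | (5E)-6,10-dimethylundeca-5,9-dienoic acid | CC(C)=CCC/C(C)=C/CCCC(=O)O
F2 | step 5 | (5E)-6,10-dimethylundeca-5,9-dienoic pivalic anhydride | CC(C)=CCC/C(C)=C/CCCC(=O)OC(=O)C(C)(C)C
F3 | step 5 | (4R)-4-benzyl-3-[(5E)-6,10-dimethylundeca-5,9-dienoyl]-1,3-oxazolidin-2-one | CC(C)=CCC/C(C)=C/CCCC(=O)N1[C@H](Cc2ccccc2)COC1=O
F4 | step 5 | sodium (Z)-enolate of (4R)-4-benzyl-3-[(5E)-6,10-dimethylundeca-5,9-dienoyl]-1,3-oxazolidin-2-one | CC(C)=CCC/C(C)=C/CC/C=C(\[O-])N1[C@H](Cc2ccccc2)COC1=O.[Na+]
F5 | step 5 | (4R)-4-benzyl-3-[(2S,5E)-2-{2-[2,5-bis(tert-butyldimethylsilyloxy)phenyl]-2-oxoethyl}-6,10-dimethylundeca-5,9-dienoyl]-1,3-oxazolidin-2-one | CC(C)=CCC/C(C)=C/CC[C@@H](CC(=O)c1cc(O[Si](C)(C)C(C)(C)C)ccc1O[Si](C)(C)C(C)(C)C)C(=O)N1[C@H](Cc2ccccc2)COC1=O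
F6 | step 4 | tert-butyl({1-[2,5-bis(tert-butyldimethylsilyloxy)phenyl]ethenyl}oxy)dimethylsilane | C=C(O[Si](C)(C)C(C)(C)C)c1cc(O[Si](C)(C)C(C)(C)C)ccc1O[Si](C)(C)C(C)(C)C
F7 | step 1 | geranyl p-tolyl sulfone, 1-{[(2E)-3,7-dimethylocta-2,6-dien-1-yl]sulfonyl}-4-methylbenzene | CC(C)=CCC/C(C)=C/CS(=O)(=O)c1ccc(C)cc1
F8 | step 1 | α-lithio derivative of geranyl p-tolyl sulfone | CC(C)=CCC/C(C)=C/C([Li])S(=O)(=O)c1ccc(C)cc1
F9 | step 1 | 2-{(4E)-5,9-dimethyl-3-[(4-methylphenyl)sulfonyl]deca-4,8-dien-1-yl}-1,3-dioxolane (racemic) | CC(C)=CCC/C(C)=C/C(CCC1OCCO1)S(=O)(=O)c1ccc(C)cc1
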